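Kushenol C is 8-lavandulylmorin, so the flavonol core is bought as morin and the complete C9 side-chain unit is attached late. The side-chain stereocentre is allylic: it carries the isopropenyl group C(=CH2)CH3. Its bond to the benzylic CH2 on C8 of ring A is therefore made by a copper-catalysed enantioselective SN2′ allylic substitution. The precursors are a C8-(pinacolboryl)methyl morin penta-MOM ether and the achiral linear (E)-2,6-dimethylhepta-2,5-dienyl phosphate. In one operation the step joins both fragments, sets the (R) centre under ligand control and transposes the trisubstituted alkene into the isopropenyl group.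

Key step: step 6

Remark: morin is taken as its commercial hydrate (dried before use). The side-chain centre of the target is (R), and the ligand enantiomer for step 6 is the one that effects Si-face attack at C3 of 9, to be fixed in a test run.

**Step 1**
Reactants: 1 morin (3,5,7,2′,4′-pentahydroxyflavone)
Product: 2 3,5,7,2′,4′-pentakis(methoxymethoxy)flavone
Conditions: NaH (7 equiv), MOMCl (7 equiv), DMF, 0 °C → rt
Reagents that add atoms: chloromethyl methyl ether (MOMCl), COCCl
Why: Williamson O-alkylation of all five phenoxides; NaH in DMF breaks the 5-OH/3-OH chelates to the C4 carbonyl so that these positions are capped too, giving base-stable acetals.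

**Step 2**
Reactants: 2 3,5,7,2′,4′-pentakis(methoxymethoxy)flavone
Product: 3 8-iodo-3,5,7,2′,4′-pentakis(methoxymethoxy)flavone
Conditions: NIS (1.1 equiv), DMF, rt, dark
Reagents that add atoms: N-iodosuccinimide, O=C1CCC(=O)N1I
Why: electrophilic aromatic iodination; C8 of ring A is activated by O1, the 7-alkoxy and the para 5-alkoxy group, and 5,7-dialkoxyflavones are known to iodinate at C8 under neutral NIS conditions.

**Step 3**
Reactants: 3 8-iodo-3,5,7,2′,4′-pentakis(methoxymethoxy)flavone; 4 bis(4,4,5,5-tetramethyl-1,3,2-dioxaborolan-2-yl)methane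
Product: 5 8-[(4,4,5,5-tetramethyl-1,3,2-dioxaborolan-2-yl)methyl]-3,5,7,2′,4′-pentakis(methoxymethoxy)flavone
Conditions: Pd[P(t-Bu)3]2 (5 mol%), KOH (8 M aq, 2 equiv), 1,4-dioxane, rt
Reagents that add atoms: none
Why: chemoselective Suzuki–Miyaura coupling of a gem-diborylmethane, in which hydroxide activates only one boryl group, so mono-arylation should give the benzylboronate, which does not couple further at rt.

**Step 4**
Reactants: 6 2-methyl-1-propenylmagnesium bromide; 7 2-methyl-2-vinyloxirane (isoprene monoxide, racemic)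
Product: 8 (2E)-2,6-dimethylhepta-2,5-dien-1-ol
Conditions: CuI (5 mol%), THF, −30 → 0 °C; aq NH4Cl; AgNO3–silica chromatography to remove the minor Z isomer
Reagents that add atoms: none
Why: copper-catalysed SN2′ (1,4-) opening of a vinyl oxirane by an alkenyl Grignard reagent, which should give mainly the E-trisubstituted allylic alcohol through the s-trans conformer.

**Step 5**
Reactants: 8 (2E)-2,6-dimethylhepta-2,5-dien-1-ol
Product: 9 diethyl (2E)-2,6-dimethylhepta-2,5-dien-1-yl phosphate
Conditions: (EtO)2P(O)Cl (1.2 equiv), pyridine (2 equiv), DMAP (cat.), CH2Cl2, 0 °C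
Reagents that add atoms: diethyl chlorophosphate, CCOP(=O)(Cl)OCC
Why: O-phosphorylation of the primary allylic alcohol without allylic transposition, installing the leaving group needed for the copper step.

**Step 6**
Reactants: 5 8-[(pinacolboryl)methyl]-3,5,7,2′,4′-pentakis(methoxymethoxy)flavone (1.0 equiv); 9 diethyl (2E)-2,6-dimethylhepta-2,5-dien-1-yl phosphate (1.5 equiv)
Product: 10 8-[(2R)-5-methyl-2-(prop-1-en-2-yl)hex-4-en-1-yl]-3,5,7,2′,4′-pentakis(methoxymethoxy)flavone (penta-MOM Kushenol C)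
Conditions: CuCl (10 mol%), chiral sulfonate-bearing imidazolinium salt (N-(2-sulfonatoaryl)-N′-aryl-4-phenylimidazolinium type, one enantiomer, 11 mol%), NaOMe (2 equiv), THF, 22 °C
Reagents that add atoms: none
Why: Proposed new method: methoxide-activated boronate 5 should transfer its stabilised benzyl group to the chiral NHC–Cu(I) centre, and the resulting benzylcopper should add in an anti-SN2′ sense to C3 of phosphate 9 to give a Cu(III) σ-allyl species whose reductive elimination forms the CH2–CH bond and leaves the double bond as the isopropenyl group. The closest known reaction type is the NHC–Cu-catalysed enantioselective SN2′ substitution of E-allylic phosphates with aryl-, alkenyl- and allenyl-B(pin) reagents and with diborylmethane (a Cu–CH2B(pin) nucleophile); a primary benzylic boronate and a 2-methyl-substituted allyl phosphate have not been shown in it. No ring is closed. The only new stereocentre is set by the ligand: its sulfonate–Na+–phosphate bridge orients the E-alkene so that copper delivers the benzyl group to the Si face of C3, which gives (R). The step needs SN2′ over SN2 selectivity, which the inner-sphere bridged pathway and the phosphate leaving group should secure, and a geometrically pure E-alkene, because the Z isomer would lead to the antipode. The MOM acetals and the chromone carbonyl should be inert to the soft benzylcopper and to NaOMe at 22 °C.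

**Step 7**
Reactants: 10 penta-MOM Kushenol C
Product: 11 Kushenol C, 8-[(2R)-5-methyl-2-(prop-1-en-2-yl)hex-4-en-1-yl]-3,5,7,2′,4′-pentahydroxyflavone
Conditions: HCl (ca. 0.5 M, from conc. aq HCl), MeOH/THF, 40 °C; NaHCO3 quench
Reagents that add atoms: none
Why: acid-catalysed acetal exchange (methanolysis of the aryl MOM ethers) should release the five phenols at a temperature low enough that the isopropenyl and prenyl alkenes are not protonated; the stereocentre is not acidic and is untouched.

**Compound list**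
1 | morin (3,5,7,2′,4′-pentahydroxyflavone) | O=c1c(O)c(-c2ccc(O)cc2O)oc2cc(O)cc(O)c12 | starting material
2 | 3,5,7,2′,4′-pentakis(methoxymethoxy)flavone | COCOc1ccc(-c2oc3cc(OCOC)cc(OCOC)c3c(=O)c2OCOC)c(OCOC)c1 | intermediate
3 | 8-iodo-3,5,7,2′,4′-pentakis(methoxymethoxy)flavone | COCOc1ccc(-c2oc3c(I)c(OCOC)cc(OCOC)c3c(=O)c2OCOC)c(OCOC)c1 | intermediate
4 | bis(4,4,5,5-tetramethyl-1,3,2-dioxaborolan-2-yl)methane | CC1(C)OB(CB2OC(C)(C)C(C)(C)O2)OC1(C)C | starting material
5 | 8-[(4,4,5,5-tetramethyl-1,3,2-dioxaborolan-2-yl)methyl]-3,5,7,2′,4′-pentakis(methoxymethoxy)flavone | COCOc1ccc(-c2oc3c(CB4OC(C)(C)C(C)(C)O4)c(OCOC)cc(OCOC)c3c(=O)c2OCOC)c(OCOC)c1 | intermediate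
6 | 2-methyl-1-propenylmagnesium bromide | CC(C)=C[Mg]Br | starting material
7 | 2-methyl-2-vinyloxirane (isoprene monoxide, racemic) | C=CC1(C)CO1 | starting material
8 | (2E)-2,6-dimethylhepta-2,5-dien-1-ol | OC/C(C)=C/CC=C(C)C | intermediate
9 | diethyl (2E)-2,6-dimethylhepta-2,5-dien-1-yl phosphate | CCOP(=O)(OCC)OC/C(C)=C/CC=C(C)C | intermediate
10 | 8-[(2R)-5-methyl-2-(prop-1-en-2-yl)hex-4-en-1-yl]-3,5,7,2′,4′-pentakis(methoxymethoxy)flavone | C=C(C)[C@H](CC=C(C)C)Cc1c(OCOC)cc(OCOC)c2c(=O)c(OCOC)c(-c3ccc(OCOC)cc3OCOC)oc12 | intermediate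
11 | Kushenol C | C=C(C)[C@H](CC=C(C)C)Cc1c(O)cc(O)c2c(=O)c(O)c(-c3ccc(O)cc3O)oc12 | target

**Step count and risks**
Total steps: 7. Longest linear sequence: 5 (steps 1, 2, 3, 6, 7); the side-chain partner takes 2 steps (4, 5).

Steps most likely to fail:

1. Step 6 (Proposed new method). Transmetalation of the hindered benzylboronate to copper may be slow, the benzylcopper may couple at the α-carbon (SN2, linear achiral isomer), or the facial selectivity may be poor. The fallback uses known chemistry, sets out from 3 (side chain from 8) and comes back at 10. Iodide 3 is formylated by Pd-catalysed reductive carbonylation (PdCl2(dppp), CO, Et3SiH, Na2CO3, DMF, 90 °C) to 8-formyl-3,5,7,2′,4′-pentakis(methoxymethoxy)flavone F1. Alcohol 8 is borylated with B2pin2 under Pd catalysis (DMSO/MeOH, cat. TsOH) to the linear 2-[(2E)-2,6-dimethylhepta-2,5-dien-1-yl]-4,4,5,5-tetramethyl-1,3,2-dioxaborolane F2. Chiral phosphoric acid-catalysed allylboration of F1 with F2 (3,3′-bis(2,4,6-triisopropylphenyl)-BINOL hydrogen phosphate, enantiomer for Si-face attack on the aldehyde, toluene, −30 °C) should pass through a chair transition state and give the anti alcohol (1S,2S)-5-methyl-2-(prop-1-en-2-yl)-1-[3,5,7,2′,4′-pentakis(methoxymethoxy)flavon-8-yl]hex-4-en-1-ol F3. Its allylic centre has the spatial arrangement required in 10. The benzylic oxygen is then removed by Barton–McCombie deoxygenation through the O-alkyl S-methyl xanthate F4 (NaH, CS2, MeI, THF, 0 °C; then Bu3SnH, AIBN, toluene, 80 °C), which gives 10.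

2. Step 2. Iodination may be poorly site-selective, with attack at C6 or at C5′ of the electron-rich 2′,4′-dioxygenated B ring. The fallback sets out from 1 and comes back at 5. A phenoxide-directed Mannich reaction of free morin (aq HCHO, Me2NH, EtOH, rt) should go ortho to the acidic 7-OH at C8, as in other 5,7-dihydroxyflavonoids, and give 8-[(dimethylamino)methyl]morin F5. Protection as in step 1 gives 8-[(dimethylamino)methyl]-3,5,7,2′,4′-pentakis(methoxymethoxy)flavone F6. Ethyl chloroformate (CH2Cl2, 0 °C → rt) cleaves the benzylic C–N bond to give 8-(chloromethyl)-3,5,7,2′,4′-pentakis(methoxymethoxy)flavone F7. Pd-catalysed Miyaura borylation of the benzylic chloride (Pd(dba)2, P(4-MeOC6H4)3, B2pin2, KOAc, toluene, 50 °C) gives 5.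

3. Step 7. Under Brønsted acid the isopropenyl or prenyl alkene may be protonated and trapped by the liberated 7-OH (chroman formation) or by methanol. The fallback changes the protecting group so that the last step needs no acid; it sets out from 1 and comes back at 11. Morin is protected with SEMCl/NaH (DMF) as 3,5,7,2′,4′-pentakis{[2-(trimethylsilyl)ethoxy]methoxy}flavone F8. This is carried through the chemistry of steps 2, 3 and 6: the 8-iodo penta-SEM flavone F9, then the 8-[(pinacolboryl)methyl] penta-SEM flavone F10, then coupling with 9 to penta-SEM Kushenol C F11. Fluoride (TBAF, THF/DMPU, 50 °C) then removes the five SEM groups under non-acidic conditions and gives 11.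

**Further compounds**
F1 | step 6 | 8-formyl-3,5,7,2′,4′-pentakis(methoxymethoxy)flavone | COCOc1ccc(-c2oc3c(C=O)c(OCOC)cc(OCOC)c3c(=O)c2OCOC)c(OCOC)c1
F2 | step 6 | 2-[(2E)-2,6-dimethylhepta-2,5-dien-1-yl]-4,4,5,5-tetramethyl-1,3,2-dioxaborolane | CC1(C)OB(C/C(C)=C/CC=C(C)C)OC1(C)C
F3 | step 6 | (1S,2S)-5-methyl-2-(prop-1-en-2-yl)-1-[3,5,7,2′,4′-pentakis(methoxymethoxy)flavon-8-yl]hex-4-en-1-ol | C=C(C)[C@H](CC=C(C)C)[C@H](O)c1c(OCOC)cc(OCOC)c2c(=O)c(OCOC)c(-c3ccc(OCOC)cc3OCOC)oc12
F4 | step 6 | O-{(1S,2S)-5-methyl-2-(prop-1-en-2-yl)-1-[3,5,7,2′,4′-pentakis(methoxymethoxy)flavon-8-yl]hex-4-en-1-yl} S-methyl carbonodithioate | C=C(C)[C@H](CC=C(C)C)[C@H](OC(=S)SC)c1c(OCOC)cc(OCOC)c2c(=O)c(OCOC)c(-c3ccc(OCOC)cc3OCOC)oc12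
F5 | step 2 | 8-[(dimethylamino)methyl]morin | CN(C)Cc1c(O)cc(O)c2c(=O)c(O)c(-c3ccc(O)cc3O)oc12
F6 | step 2 | 8-[(dimethylamino)methyl]-3,5,7,2′,4′-pentakis(methoxymethoxy)flavone | CN(C)Cc1c(OCOC)cc(OCOC)c2c(=O)c(OCOC)c(-c3ccc(OCOC)cc3OCOC)oc12
F7 | step 2 | 8-(chloromethyl)-3,5,7,2′,4′-pentakis(methoxymethoxy)flavone | ClCc1c(OCOC)cc(OCOC)c2c(=O)c(OCOC)c(-c3ccc(OCOC)cc3OCOC)oc12
F8 | step 7 | 3,5,7,2′,4′-pentakis{[2-(trimethylsilyl)ethoxy]methoxy}flavone | C[Si](C)(C)CCOCOc1ccc(-c2oc3cc(OCOCC[Si](C)(C)C)cc(OCOCC[Si](C)(C)C)c3c(=O)c2OCOCC[Si](C)(C)C)c(OCOCC[Si](C)(C)C)c1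
F9 | step 7 | 8-iodo-3,5,7,2′,4′-pentakis{[2-(trimethylsilyl)ethoxy]methoxy}flavone | C[Si](C)(C)CCOCOc1ccc(-c2oc3c(I)c(OCOCC[Si](C)(C)C)cc(OCOCC[Si](C)(C)C)c3c(=O)c2OCOCC[Si](C)(C)C)c(OCOCC[Si](C)(C)C)c1
F10 | step 7 | 8-[(4,4,5,5-tetramethyl-1,3,2-dioxaborolan-2-yl)methyl]-3,5,7,2′,4′-pentakis{[2-(trimethylsilyl)ethoxy]methoxy}flavone | C[Si](C)(C)CCOCOc1ccc(-c2oc3c(CB4OC(C)(C)C(C)(C)O4)c(OCOCC[Si](C)(C)C)cc(OCOCC[Si](C)(C)C)c3c(=O)c2OCOCC[Si](C)(C)C)c(OCOCC[Si](C)(C)C)c1
F11 | step 7 | 8-[(2R)-5-methyl-2-(prop-1-en-2-yl)hex-4-en-1-yl]-3,5,7,2′,4′-pentakis{[2-(trimethylsilyl)ethoxy]methoxy}flavone | C=C(C)[C@H](CC=C(C)C)Cc1c(OCOCC[Si](C)(C)C)cc(OCOCC[Si](C)(C)C)c2c(=O)c(OCOCC[Si](C)(C)C)c(-c3ccc(OCOCC[Si](C)(C)C)cc3OCOCC[Si](C)(C)C)oc12
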